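All constants come from no measurement; the rest is arithmetic.

Judge these flasks first by where each must end, then by how fast it gets there.

all flasks: D 0.615 M; time 80 min
- violet: L 0.41 M; X 0.287 M (in portions, 5, over 50 min); first portion at the start, last at 50 min
- green: L 0.41 M; X 0.287 M (fed, over 50 min); all else is in the flask from the start; the feed brings no volume worth counting
- red: L 0.41 M (fed, over 50 min); X 0.287 M; all else is in the flask from the start; the feed brings no volume worth counting
- ochre: L 0.41 M; X 0.287 M; everything together at the start

    X + Z → X.Z (k1 = 12 /M/min)
    X ⇌ E (K2 = 1.7, k2 = 0.75 /min)
    D + Z → D.Z (k3 = 2.1 /M/min)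
    L ⇌ Z (K4 = 0.15, k4 = 0.081 /min)
    L + X.Z ⇌ L.X.Z, settled at all times (K5 = 6.1 /M)

- a species is counted by the L in it: one L.X.Z counts as two
- amounts and yields of X.Z count L.X.Z too
- in an amount of X.Z, one L.X.Z counts as one X.Z
- run time (violet): 80 min

1. which flask leads in amount of X.Z, in percent of the L charged ("all alike" within 1.5 percentage points) (violet / green / red / ochre / all alike)
2. how much X.Z is there at the end, in percent of the L charged: violet
3. how much X.Z is there at the end, in percent of the L charged: green
4. how much X.Z is there at the end, in percent of the L charged: red
5. how much X.Z is there at the end, in percent of the L charged: ochre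

**Two captors.** L gives Z with a half-life of 8.6 min, while Z lasts 0.20 min against X and 0.54 min against D, so Z stays tiny. X and E balance within 0.582 min, quicker than that half-life of L, so I treat them as one pool. The capture ratio, 2.12, is the constant of X on Z, thinned by the free part of that pool, over the constant of D on Z. It is a selectivity factor.

**The level.** With the pool and D both fully charged, the fraction of pool left equals the fraction of D left raised to the capture ratio, and no clock enters. Try 0.625 of D left. Then X.Z takes 44.1 % of the L and D.Z takes 56.2 %, which together account for the charge, so the trial stands.

**The curve.** In ochre, X takes a share of 0.497 at first, so X.Z climbs at 0.0402 /min of the charge. Its knee I put past L's forward half-life, with Z returning to L and step 5 starting at a binding strength of 2.5. Then it creeps towards 44.1 %. Red aims at the same level, with its knee after the feed ends at 50 min.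

**Green's share.** In green, leaving step 5 aside, Z falls back to L at 0.540 /min against 1.29 /min onward to D, so L's net loss runs at 0.0571 /min. Half the release of Z has then come by 12.1 min, a quarter of the way through the feed, and I take D as down by half the L charge at that moment. The capture ratio then gives 26.4 %. I leave violet unreckoned, noting that 20.0 % of its X is in at the start.

**The forecast.** It named ochre as leader, with 43 %, red 40 %, violet 26.5 % and green 23 %, below my green: “feeding X late hands the early Z to D”.

**The flasks.** Ochre leads with 42.3 %, then red 38.8 %, violet 25.4 % and green 24.3 %. Ochre and red reach 44.2 % and 43.8 % after 800 min, so their gap at 42.3 % against 38.8 % is one of time. Green reaches 25.9 %, so its gap is one of level. Now charge green with 1.0 M of D. The same reckoning moves the halfway moment to 10.8 min and gives 14.1 %. That flask holds 15.8 % of X.Z at 80.0 min, with 1.00 % of L left.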